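## Structural features

Nakijiquinone E contains two rearranged-drimane (avarane) trans-decalins. They are numbered here C1–C10, with C11 the CH2 on C9 and β the face of the C5 methyl. One decalin has an exocyclic C4=CH2 and is joined through C11 to C5 of a methyl 3-amino-2,4-dihydroxybenzoate. The other has a C3=C4 alkene and is joined through its C11 to C3 of a 2-hydroxy-1,4-benzoquinone; the benzoate nitrogen sits on C5 of that quinone, so the halves meet at one N–C bond of a vinylogous amide. Each decalin has four contiguous stereocentres: quaternary C5 (β-methyl), C10 (α-H, trans fusion), quaternary C9 (β-methyl, α-C11) and C8 (β-methyl), with the C5 and C9 methyls 1,3-syn-diaxial across ring B. The fragile groups are the aminohydroxyquinone (redox-active, sensitive to base and nucleophiles), the aminoresorcinol (air oxidation), the exocyclic alkene (acid-induced migration or cationic cyclisation onto the ortho phenol) and the methyl ester. The real difficulty is the pair of quaternary carbons C5 and C9 in defined absolute configuration, needed twice, next to a neopentyl C11 that cannot be made by substitution; the second is that the two decalins differ only in alkene position. The key step exploits ring B: C5 and C9 are the ends of a cyclohexene formed from a dienophile C5=C10 and a diene C6=C7–C8=C9, and C1 and C4 of ring A map onto the two carbonyls of a methoxy-methyl-benzoquinone whose methyl-bearing alkene is C5=C10.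

## Logic of the disconnections

38 to 27 and 37. The N–C bond between the nitrogen of the benzoate ring and quinone carbon C5 is cut, because it is the only link between the halves and is a vinylogous amide that forms by addition–elimination on a vinylogous ester. This halves the problem. The forward step needs the nitrogen of 37 to react in preference to its two phenols, and neither partner may be oxidised.

27 to 26 to 25. The quinone carbonyls and the free hydroxyl are taken back to four aryl methyl ethers. This turns a sensitive quinone into a robust arene that tolerates organometallic and radical steps. The forward demand is oxidation to one para-quinone and hydrolysis of only the methoxy group next to the alkyl chain.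

25 to 24. The C3=C4 alkene is traced to the exocyclic C4=CH2 isomer. Both halves then come from one decalin series, and the endocyclic alkene is made by isomerisation downhill. The forward step must stop at C3=C4, which the quaternary C5 ensures.

24 to 23 to 22 to 19 and 21. The C11–aryl bond is cut. C11 is neopentyl and substitution there is not feasible, so the bond is made by carbonyl addition to 19 and the carbinol oxygen is then removed by a radical. The forward demand is addition of a di-ortho-substituted aryl metal to a hindered but non-enolisable aldehyde.

37 to 36 to 35. The C3–N bond of the benzoate ring is cut, because C3 is the only ring position activated by both hydroxyls once C5 carries the decalin. The nitrogen is therefore introduced last, by electrophilic substitution that does not touch the exocyclic alkene. The forward demand is coupling at a position flanked by two oxygens.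

35 to 34 to 33 to 32 to 19 and 31; 31 to 30 to 29 to 28. The same C11–aryl cut is made, with the ester already in place on the aryl metal. This avoids later carboxylation. The forward demand is a halogen–metal exchange that tolerates the ester.

19 to 18 to 17 to 16. The exocyclic C=C at C4 is cut back to a C4 ketone and C11 is taken down to the silyl ether. The ketone is the one function from which both alkene isomers can be reached. The forward demand is methylenation next to the quaternary C5.

16 to 14 to 13. The C–H bonds at C2, C3, C7 and C8 are traced to the C2-methoxy enone and the C7=C8 alkene. The forward demand is delivery of hydrogen to C8 from the α face and loss of the C2 oxygen without affecting C4.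

13 to 11 to 10 to 8. The C1–H and C10–H bonds are traced to the C1 ketone. C10–H is the only enolisable hydrogen in 8, so one enolisation both activates the C1 oxygen for removal and erases the cis C10 centre. The forward demand is that C10 be reprotonated from the α face.

8 to 2 and 7. C5–C6 and C9–C10 are cut, opening ring B. Both quaternary carbons and their 1,3-relationship come from one cycloaddition of two small achiral components. The forward demand is site, regio, endo and enantiofacial control with a fully substituted diene terminus.

7 to 6 to 5 to 4 to 3, and 2 to 1. The C7–C8 single bond of the diene (vinyl to alkene carbon) is cut. The tetrasubstituted alkene geometry decides the C9 configuration, so it is fixed at the enol sulfonate stage and carried through with retention. An enone olefination would give an E/Z mixture and compete with conjugate addition. 2 comes from 1 by para-oxidation.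

## Other disconnections considered

Alternative 1: Ring B is cut at C5–C10 and C8–C9, and ring A forms through the tether. Forward, the acyclic vinylallene enal A1 would undergo an intramolecular Diels–Alder reaction, with its (E)-2-methyl-enal activated by a chiral oxazaborolidinium salt, to give the trans-decalin dienyl aldehyde A2. In its favour, the trans ring fusion follows directly from the enal geometry and a formyl-endo transition state, so no C10 correction is needed; on this point it is better than the chosen plan. C11 arrives as the aldehyde and C4 as a masked ketone with no surplus oxygen on ring A, which is also better. Enal activation is the best-established use of this catalyst class, so it is at least equal there. Against it, A2 carries C8 as an exocyclic methylene inside a 1,3-diene (C6=C7–C8=CH2), which must be reduced twice with control at C8 beside a neopentyl aldehyde. A1 also combines an allene, a trisubstituted (E)-alkene, a ketal and a trisubstituted enal in one chain and needs a long linear preparation. Both plans rely on a concerted [4+2] step that creates C5 and C9. This one is longer before the key step and shorter after it, so the totals should be similar, but the chosen plan starts from two components made in at most four steps each.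

Alternative 2: The quinone ring itself is cut (bond q4–q5), so the ring would be built on the nitrogen. Forward, the 4-alkenyl-4-hydroxy-3-(arylamino)cyclobutenone A3 would open on heating to a dienylketene, close by a six-electron electrocyclisation and tautomerise to the hydroquinone A4 (Moore-type ring expansion). In its favour, the positions of nitrogen, oxygen and alkyl group are fixed by construction and do not depend on the nucleophilicity of a hindered aniline; on regiochemistry of the union it is better than the chosen final step. The key step also runs under neutral thermal conditions. Against it, both decalins and the aryl amine are still needed, so it complements the decalin strategy and does not replace it. It requires a metallated 2-ethoxyvinyl unit on a neopentyl carbon. After the union it needs oxidation to the quinone, cleavage of the ethyl ether and removal of two acetal protecting groups in the presence of the acid-sensitive exocyclic alkene, where the chosen plan ends at the union. On step economy it is therefore worse; on mechanism it is a pericyclic cascade of comparable reliability.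

Alternative 3: C4–C5 and C9–C10 are cut together with the biosynthetic rearrangement. Forward, a clerodane-type cyclase would convert geranylgeranyl diphosphate A5 into kolavenyl diphosphate A6 of the enantiomeric series that matches the target. In its favour, one step makes both rings, all four stereocentres and the C3=C4 alkene with no protecting groups; for the decalin itself this step economy is far better than any chemical route, the chosen one included. Against it, A6 is a C20 unit whose chain beyond C11 must be degraded by five carbons before an aryl group can be attached at C11. It gives only the endocyclic alkene, so the exocyclic half would need a contra-thermodynamic isomerisation. An enzyme of the required enantiomeric series and a preparative supply of A5 are also needed. The chosen plan gives the exocyclic isomer first and reaches the endocyclic one downhill, and it delivers C11 at the aldehyde level with no chain to remove.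

Key step: step 6

Remarks on the chemistry (assumptions):
- The key-step structures were checked against the target. The (E)-diene has the C9 methyl inside and CH2OSi outside; adduct 8 as written has C5 and C9 in the target configuration and H-10 cis to the C5 methyl. No structure needed correction.
- The sense of induction in step 6 is assigned from the accepted binding model (boron on the C1 oxygen syn to C10–H, diene onto the face away from the geminal phenyl group). By this analysis the (R)-configured catalyst is required; if the model failed for this diene, the mirror-image catalyst would be used with no other change.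
- Compound 14 is a mixture of C2 epimers, and 22, 23, 32 and 33 are mixtures of epimers at the carbinol carbon C11; these centres are removed later.

## Route

Step 1
Reactants: 1 2-methoxy-5-methylphenol
Product: 2 2-methoxy-5-methyl-1,4-benzoquinone
Conditions: ON(SO3K)2 (2.2 equiv), KH2PO4, H2O/acetone, 23 °C
Reagents that add atoms: potassium nitrosodisulfonate, [K+].[K+].[O]N(S(=O)(=O)[O-])S(=O)(=O)[O-]
Why: Teuber oxidation: the phenoxyl radical made by the first equivalent is trapped by a second equivalent at the free para position and loses imidodisulfonate to give the para-quinone.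

Step 2
Reactants: 3 methyl 2-methyl-3-oxobutanoate
Product: 4 methyl (E)-2-methyl-3-(4-methylphenylsulfonyloxy)but-2-enoate
Conditions: TsCl, N-methylimidazole, Et3N, MeCN, 0 to 23 °C
Reagents that add atoms: 4-methylbenzenesulfonyl chloride, Cc1ccc(cc1)S(=O)(=O)Cl
Why: Stereoselective enol sulfonylation of an α-substituted β-keto ester: with an amine base the non-chelated enolate reacts with the N-sulfonylimidazolium, which places the sulfonate trans to the ester (E).

Step 3
Reactants: 4 methyl (E)-2-methyl-3-(4-methylphenylsulfonyloxy)but-2-enoate
Product: 5 methyl (E)-2,3-dimethylpenta-2,4-dienoate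
Conditions: potassium vinyltrifluoroborate, Pd(OAc)2 (3 mol %), 2-dicyclohexylphosphino-2′,6′-dimethoxybiphenyl (6 mol %), K2CO3, THF/H2O, 65 °C
Reagents that add atoms: potassium vinyltrifluoroborate, C=C[B-](F)(F)F.[K+]
Why: Suzuki–Miyaura coupling of an enol tosylate; oxidative addition and reductive elimination at the sp2 carbon go with retention, so the tetrasubstituted alkene geometry of 4 is carried into the diene (vinyl trans to the ester).

Step 4
Reactants: 5 methyl (E)-2,3-dimethylpenta-2,4-dienoate
Product: 6 (E)-2,3-dimethylpenta-2,4-dien-1-ol
Conditions: (i-Bu)2AlH (2.2 equiv), CH2Cl2, −78 °C; aqueous potassium sodium tartrate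
Reagents that add atoms: none
Why: 1,2-Reduction of a conjugated ester by an aluminium hydride gives the allylic alcohol and leaves the diene untouched.

Step 5
Reactants: 6 (E)-2,3-dimethylpenta-2,4-dien-1-ol
Product: 7 (E)-tert-butyl(2,3-dimethylpenta-2,4-dienyloxy)dimethylsilane
Conditions: t-BuMe2SiCl, imidazole, CH2Cl2, 0 °C
Reagents that add atoms: tert-butyldimethylsilyl chloride, CC(C)(C)[Si](C)(C)Cl
Why: Silylation of a primary allylic alcohol; the silyl ether should survive the later Lewis acid, base, dissolving-metal and hydrogenation steps.

Step 6
Reactants: 2 2-methoxy-5-methyl-1,4-benzoquinone; 7 (E)-tert-butyl(2,3-dimethylpenta-2,4-dienyloxy)dimethylsilane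
Product: 8 (4aS,8S,8aR)-8-(tert-butyldimethylsilyloxymethyl)-2-methoxy-4a,7,8-trimethyl-4a,5,8,8a-tetrahydronaphthalene-1,4-dione (cis-fused endo adduct)
Conditions: (R)-oxazaborolidinium triflimide (20 mol %; from (R)-3,3-diphenyl-1-(2-methylphenyl)tetrahydro-1H,3H-pyrrolo[1,2-c][1,3,2]oxazaborole and HN(SO2CF3)2), CH2Cl2, −78 to −40 °C
Reagents that add atoms: none
Why: This is a concerted, asynchronous endo [4+2] cycloaddition of a Lewis-acid-activated quinone with a 1,1,2-trisubstituted diene, and the closest known class is the oxazaborolidinium-catalysed enantioselective quinone Diels–Alder reaction. Boron binds the C1 carbonyl oxygen on the lone pair syn to C10–H, which makes C5 the most electrophilic carbon, so the unhindered C6H2 terminus bonds to C5 and the fully substituted C9 bonds to C10–H; the opposite regiochemistry would join two fully substituted carbons and is sterically excluded. Ring B (C5–C6–C7–C8–C9–C10) closes by suprafacial formation of the C5–C6 and C9–C10 bonds in one six-electron step. The methoxy-bearing alkene is a vinylogous ester and should not compete, so the methyl-bearing alkene C5=C10 is the only dienophile. C5 and C10 come out cis because the dienophile geometry is retained. At C9 the (E)-diene has its methyl inside and CH2OSi outside, and the endo transition state (quinone ring under the diene) therefore puts the C9 methyl syn to the C5 methyl and C11 anti. The absolute configuration at C5 and C9 is set by the catalyst, whose geminal phenyl group covers one face of C5=C10 so that the diene adds to the other. The reaction needs site, regio, endo and enantiofacial selectivity; the C8 methyl helps by destabilising the s-trans conformer, which offsets the cost of the inside methyl in the reactive s-cis form.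

Step 7
Reactants: 8 cis-fused endo adduct
Product: 10 C1 enol triflate of 8 (ring A: C4 ketone; C2(OMe)=C3; C1(OTf)=C10), via potassium C1(10)-enolate 9 (not isolated)
Conditions: KN(SiMe3)2, THF, −78 °C; PhN(SO2CF3)2, −78 to 0 °C
Reagents that add atoms: N-phenylbis(trifluoromethanesulfonimide), O=S(=O)(N(c1ccccc1)S(=O)(=O)C(F)(F)F)C(F)(F)F
Why: C10–H is the only enolisable hydrogen of 8 (C2 and C3 are sp2, C5 is quaternary), so one enolate and one enol triflate should form; the step erases the cis C10 centre and activates the C1 oxygen for removal.

Step 8
Reactants: 10 C1 enol triflate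
Product: 11 dienone (ring A: C4 ketone; C2(OMe)=C3; C1H=C10; ring B: C7=C8; 5β-Me; 9β-Me; 9α-CH2OSi)
Conditions: Pd(OAc)2 (5 mol %), PPh3 (10 mol %), n-Bu3N, HCO2H, DMF, 60 °C
Reagents that add atoms: none
Why: Palladium-catalysed formate reduction of an enol triflate: oxidative addition, exchange of triflate for formate, loss of CO2 and C–H reductive elimination replace C1–O by C1–H without reducing the alkenes.

Step 9
Reactants: 11 dienone
Product: 13 trans-fused vinylogous ester (ring A: C4 ketone; C2(OMe)=C3; C1H2; H-10 α), via lithium dienolate 12 (not isolated)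
Conditions: Li (2.5 equiv), NH3(l)/THF, t-BuOH (1 equiv), −78 °C; NH4Cl; then DBU (cat.), CH2Cl2, 23 °C
Reagents that add atoms: none
Why: Dissolving-metal (Birch-type) 1,6-reduction of a linear dienone: two electrons and one proton add, the proton at the δ-carbon C10, axial to ring A and anti to the axial C5 methyl, which gives the trans fusion (α-H). The dienolate 12 is inert to further reduction; protonation on quench and base equilibration give the conjugated vinylogous ester.

Step 10
Reactants: 13 trans-fused vinylogous ester
Product: 14 β-methoxy ketone (C2-OMe, C4 ketone, saturated rings, 8β-Me; C2 epimers)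
Conditions: H2 (4 atm), Pd/C (palladium on carbon), EtOAc, 23 °C
Reagents that add atoms: none
Why: Heterogeneous hydrogenation: the β face of ring B is covered by the axial C5 and C9 methyls, so hydrogen should add to C7=C8 from the α face and make C8 β-methyl (equatorial); the vinylogous ester alkene is saturated in the same operation.

Step 11
Reactants: 14 β-methoxy ketone
Product: 16 decalin-4-one (C1–C3 CH2; 5β-Me; 8β-Me; 9β-Me; 9α-CH2OSi; H-10 α), via C2=C3 enone 15 (not isolated)
Conditions: DBU, PhMe, 80 °C; then Pd/C (palladium on carbon), H2 (1 atm), 23 °C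
Reagents that add atoms: none
Why: E1cB loss of methanol from the β-methoxy ketone gives the enone, whose disubstituted alkene is hydrogenated at once; the only α-carbon with hydrogen is C3, so no stereocentre is at risk.

Step 12
Reactants: 16 decalin-4-one
Product: 17 exocyclic alkene silyl ether (C4=CH2)
Conditions: Ph3PCH3Br, KOt-Bu, PhMe, 90 °C
Reagents that add atoms: methyltriphenylphosphonium bromide, C[P+](c1ccccc1)(c1ccccc1)c1ccccc1.[Br-]
Why: Wittig methylenation of a ketone flanked by a quaternary carbon, run hot with a non-nucleophilic base as is usual for this hindered decalone class.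

Step 13
Reactants: 17 exocyclic alkene silyl ether
Product: 18 C11 alcohol
Conditions: Bu4NF, THF, 50 °C
Reagents that add atoms: none
Why: Fluoride cleavage of the neopentyl silyl ether; nothing else in the molecule reacts with fluoride.

Step 14
Reactants: 18 C11 alcohol
Product: 19 C11 aldehyde (4(exo)-methylene; 5β,8β,9β-trimethyl; 9α-CHO; H-10 α)
Conditions: (n-Pr4N)RuO4 (5 mol %), N-methylmorpholine N-oxide, 4 Å sieves, CH2Cl2, 23 °C
Reagents that add atoms: none
Why: Perruthenate-catalysed (Ley–Griffith) oxidation of a primary alcohol; C9 is quaternary, so the aldehyde can neither enolise nor epimerise.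

Step 15
Reactants: 20 1,2,4,5-tetramethoxybenzene; 19 C11 aldehyde
Product: 22 benzylic carbinol (C11(OH) bearing 2,3,5,6-tetramethoxyphenyl), via 2,3,5,6-tetramethoxyphenyllithium 21 (not isolated)
Conditions: n-BuLi, THF, 0 °C; then 19, −78 to 0 °C; H2O
Reagents that add atoms: none
Why: Directed ortho-lithiation between two methoxy groups gives the aryllithium, which adds to the non-enolisable neopentyl aldehyde; the new carbinol centre is removed in step 17.

Step 16
Reactants: 22 benzylic carbinol
Product: 23 S-methyl xanthate of 22
Conditions: NaN(SiMe3)2, THF, −78 °C; CS2; MeI, −78 to 23 °C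
Reagents that add atoms: carbon disulfide, S=C=S; iodomethane, CI
Why: Xanthate formation from the hindered alkoxide by addition to carbon disulfide and S-methylation.

Step 17
Reactants: 23 S-methyl xanthate
Product: 24 exocyclic-alkene arene (C11H2 bearing 2,3,5,6-tetramethoxyphenyl)
Conditions: Bu3SnH, AIBN, PhMe, 110 °C
Reagents that add atoms: none
Why: Barton–McCombie deoxygenation: the stannyl radical adds to sulfur, the benzylic C–O bond fragments and the benzylic radical takes hydrogen from the stannane; the exocyclic alkene is too remote to cyclise.

Step 18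
Reactants: 24 exocyclic-alkene arene
Product: 25 endocyclic-alkene arene (C3=C4, 4-methyl)
Conditions: RhCl3·3H2O (20 mol %), EtOH, 80 °C
Reagents that add atoms: none
Why: Rhodium-hydride addition–elimination moves the exocyclic alkene to the more substituted C3=C4 position, the thermodynamic end point, because C5 is quaternary and blocks further migration.

Step 19
Reactants: 25 endocyclic-alkene arene
Product: 26 2,5-dimethoxy-3-(decalinylmethyl)-1,4-benzoquinone
Conditions: (NH4)2Ce(NO3)6, MeCN/H2O, 0 °C
Reagents that add atoms: water, O
Why: Oxidative demethylation of a para-dimethoxyarene; the two possible para pairs are related by the symmetry of the aryl ring and give the same quinone.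

Step 20
Reactants: 26 dimethoxyquinone
Product: 27 2-hydroxy-5-methoxy-3-(decalinylmethyl)-1,4-benzoquinone
Conditions: KOH, MeOH/H2O, 23 °C; then dilute HCl
Reagents that add atoms: potassium hydroxide, [K+].[OH-]
Why: Addition–elimination at a vinylogous ester: the methoxy group next to the alkyl substituent is twisted out of conjugation and is the one replaced, as in the hydroxy-methoxy quinones of this family; the hydroxyquinone anion resists a second hydrolysis.

Step 21
Reactants: 28 methyl 2,4-dihydroxybenzoate
Product: 29 methyl 2,4-dihydroxy-5-iodobenzoate
Conditions: ICl, AcOH, 23 °C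
Reagents that add atoms: iodine monochloride, ICl
Why: Electrophilic iodination para to the 2-hydroxyl and ortho to the 4-hydroxyl; iodine monochloride in acid favours C5 over the position between the hydroxyls.

Step 22
Reactants: 29 methyl 2,4-dihydroxy-5-iodobenzoate
Product: 30 methyl 5-iodo-2,4-bis(methoxymethoxy)benzoate
Conditions: NaH, MeOCH2Cl, DMF, 0 to 23 °C
Reagents that add atoms: chloromethyl methyl ether, COCCl
Why: O-Alkylation of both phenoxides; sodium hydride also deprotonates the hydrogen-bonded 2-hydroxyl.

Step 23
Reactants: 30 methyl 5-iodo-2,4-bis(methoxymethoxy)benzoate; 19 C11 aldehyde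
Product: 32 benzylic carbinol (C11(OH) on C5 of the protected benzoate), via arylmagnesium chloride 31 (not isolated)
Conditions: i-PrMgCl·LiCl, THF, −30 °C; then 19, −30 to 0 °C; aqueous NH4Cl
Reagents that add atoms: none
Why: Iodine–magnesium exchange is faster than attack on the ester at low temperature, and the resulting arylmagnesium adds to the neopentyl aldehyde.

Step 24
Reactants: 32 benzylic carbinol
Product: 33 S-methyl xanthate of 32
Conditions: NaN(SiMe3)2, THF, −78 °C; CS2; MeI, −78 to 0 °C
Reagents that add atoms: carbon disulfide, S=C=S; iodomethane, CI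
Why: Xanthate formation as in step 16; the amide base and low temperature spare the methyl ester.

Step 25
Reactants: 33 S-methyl xanthate
Product: 34 methyl 5-(decalinylmethyl)-2,4-bis(methoxymethoxy)benzoate (exocyclic alkene)
Conditions: Bu3SnH, AIBN, PhMe, 110 °C
Reagents that add atoms: none
Why: Barton–McCombie deoxygenation of the benzylic xanthate, as in step 17.

Step 26
Reactants: 34 bis(methoxymethyl) ether
Product: 35 methyl 5-(decalinylmethyl)-2,4-dihydroxybenzoate
Conditions: ZnBr2, n-PrSH, CH2Cl2, 0 °C
Reagents that add atoms: none
Why: Lewis-acid-assisted transfer of the methoxymethyl groups to the thiol under non-protic conditions, which should leave the exocyclic alkene in place.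

Step 27
Reactants: 35 methyl 5-(decalinylmethyl)-2,4-dihydroxybenzoate
Product: 36 C3 azo compound (3-(4-nitrophenyldiazenyl) derivative of 35)
Conditions: 4-nitrobenzenediazonium tetrafluoroborate, pyridine/THF, 0 °C
Reagents that add atoms: 4-nitrobenzenediazonium tetrafluoroborate, [O-][N+](=O)c1ccc(cc1)[N+]#N.F[B-](F)(F)F
Why: Azo coupling, an electrophilic aromatic substitution by a reagent that does not react with alkenes; C3 is the only open ring position ortho or para to a hydroxyl.

Step 28
Reactants: 36 C3 azo compound
Product: 37 methyl 3-amino-5-(decalinylmethyl)-2,4-dihydroxybenzoate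
Conditions: Na2S2O4, EtOH/H2O, 60 °C, argon
Reagents that add atoms: none
Why: Reductive cleavage of the azo N=N bond by dithionite, the classical route to ortho-aminophenols; alkene and ester are inert, and the nitro group of the by-product is reduced as well.

Step 29
Reactants: 27 hydroxy methoxy quinone; 37 aryl amine
Product: 38 nakijiquinone E
Conditions: EtOH, 45 °C, argon, dark
Reagents that add atoms: none
Why: Addition–elimination at the vinylogous ester carbon C5 of the quinone: the aniline nitrogen adds, methanol is lost and the vinylogous amide forms; the nitrogen is the most nucleophilic site of 37, and the quinone has only one leaving group.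

## Compound list

1 | 2-methoxy-5-methylphenol | COc1ccc(C)cc1O | starting material
2 | 2-methoxy-5-methyl-1,4-benzoquinone | COC1=CC(=O)C(C)=CC1=O | intermediate
3 | methyl 2-methyl-3-oxobutanoate | COC(=O)C(C)C(C)=O | starting material
4 | methyl (E)-2-methyl-3-(4-methylphenylsulfonyloxy)but-2-enoate (sulfonate trans to ester) | Cc1ccc(cc1)S(=O)(=O)O/C(C)=C(C)/C(=O)OC | intermediate
5 | methyl (E)-2,3-dimethylpenta-2,4-dienoate (vinyl trans to ester) | C=C/C(C)=C(C)/C(=O)OC | intermediate
6 | (E)-2,3-dimethylpenta-2,4-dien-1-ol | C=C/C(C)=C(C)/CO | intermediate
7 | (E)-tert-butyl(2,3-dimethylpenta-2,4-dienyloxy)dimethylsilane | C=C/C(C)=C(C)/CO[Si](C)(C)C(C)(C)C | intermediate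
8 | (4aS,8S,8aR)-8-(tert-butyldimethylsilyloxymethyl)-2-methoxy-4a,7,8-trimethyl-4a,5,8,8a-tetrahydronaphthalene-1,4-dione; cis-fused; C5-Me, C9-Me and H-10 β, C11 α | COC1=CC(=O)[C@@]2(C)CC=C(C)[C@@](C)(CO[Si](C)(C)C(C)(C)C)[C@H]2C1=O | intermediate
9 | potassium C1(10)-enolate of 8 | COC1=CC(=O)[C@@]2(C)CC=C(C)[C@@](C)(CO[Si](C)(C)C(C)(C)C)C2=C1[O-].[K+] | intermediate
10 | C1 enol triflate of 8 (C1(OTf)=C10; C2(OMe)=C3; C4 ketone; C7=C8) | COC1=CC(=O)[C@@]2(C)CC=C(C)[C@@](C)(CO[Si](C)(C)C(C)(C)C)C2=C1OS(=O)(=O)C(F)(F)F | intermediate
11 | dienone (C1H=C10; C2(OMe)=C3; C4 ketone; C7=C8; 5β-Me; 9β-Me; 9α-CH2OSi) | COC1=CC(=O)[C@@]2(C)CC=C(C)[C@@](C)(CO[Si](C)(C)C(C)(C)C)C2=C1 | intermediate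
12 | lithium dienolate (C4(OLi)=C3; C2(OMe)=C1; H-10 α) | COC1C=C([O-])[C@@]2(C)CC=C(C)[C@@](C)(CO[Si](C)(C)C(C)(C)C)[C@@H]2C=1.[Li+] | intermediate
13 | trans-fused vinylogous ester (C4 ketone; C2(OMe)=C3; C1H2; H-10 α; C7=C8) | COC1=CC(=O)[C@@]2(C)CC=C(C)[C@@](C)(CO[Si](C)(C)C(C)(C)C)[C@@H]2C1 | intermediate
14 | β-methoxy ketone (C2-OMe, epimers; C4 ketone; 5β,8β,9β-trimethyl; 9α-CH2OSi; H-10 α) | COC1CC(=O)[C@@]2(C)CC[C@H](C)[C@@](C)(CO[Si](C)(C)C(C)(C)C)[C@@H]2C1 | intermediate
15 | C2=C3 enone (C4 ketone; 5β,8β,9β-trimethyl; 9α-CH2OSi; H-10 α) | C1=CC(=O)[C@@]2(C)CC[C@H](C)[C@@](C)(CO[Si](C)(C)C(C)(C)C)[C@@H]2C1 | intermediate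
16 | trans-decalin-4-one (5β,8β,9β-trimethyl; 9α-CH2OSi; H-10 α) | C1CC(=O)[C@@]2(C)CC[C@H](C)[C@@](C)(CO[Si](C)(C)C(C)(C)C)[C@@H]2C1 | intermediate
17 | 4-methylene trans-decalin 11-silyl ether | C1CC(=C)[C@@]2(C)CC[C@H](C)[C@@](C)(CO[Si](C)(C)C(C)(C)C)[C@@H]2C1 | intermediate
18 | 4-methylene trans-decalin C11 alcohol (5S,8S,9R,10S series of the target) | C1CC(=C)[C@@]2(C)CC[C@H](C)[C@@](C)(CO)[C@@H]2C1 | intermediate
19 | 4-methylene trans-decalin C11 aldehyde (5β,8β,9β-trimethyl; 9α-CHO; H-10 α) | C1CC(=C)[C@@]2(C)CC[C@H](C)[C@@](C)(C=O)[C@@H]2C1 | intermediate
20 | 1,2,4,5-tetramethoxybenzene | COc1cc(OC)c(OC)cc1OC | starting material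
21 | 2,3,5,6-tetramethoxyphenyllithium | COc1cc(OC)c(OC)c([Li])c1OC | intermediate
22 | C11 carbinol bearing 2,3,5,6-tetramethoxyphenyl (C11 epimers; exocyclic alkene) | C1CC(=C)[C@@]2(C)CC[C@H](C)[C@@](C)(C(O)c3c(OC)c(OC)cc(OC)c3OC)[C@@H]2C1 | intermediate
23 | O-alkyl S-methyl xanthate of 22 | C1CC(=C)[C@@]2(C)CC[C@H](C)[C@@](C)(C(OC(=S)SC)c3c(OC)c(OC)cc(OC)c3OC)[C@@H]2C1 | intermediate
24 | 3-(decalinylmethyl)-1,2,4,5-tetramethoxybenzene, exocyclic C4=CH2 | C1CC(=C)[C@@]2(C)CC[C@H](C)[C@@](C)(Cc3c(OC)c(OC)cc(OC)c3OC)[C@@H]2C1 | intermediate
25 | 3-(decalinylmethyl)-1,2,4,5-tetramethoxybenzene, endocyclic C3=C4 | C1C=C(C)[C@@]2(C)CC[C@H](C)[C@@](C)(Cc3c(OC)c(OC)cc(OC)c3OC)[C@@H]2C1 | intermediate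
26 | 2,5-dimethoxy-3-(decalinylmethyl)-1,4-benzoquinone (endocyclic alkene) | C1C=C(C)[C@@]2(C)CC[C@H](C)[C@@](C)(CC3=C(OC)C(=O)C=C(OC)C3=O)[C@@H]2C1 | intermediate
27 | 2-hydroxy-5-methoxy-3-(decalinylmethyl)-1,4-benzoquinone (endocyclic alkene) | C1C=C(C)[C@@]2(C)CC[C@H](C)[C@@](C)(CC3=C(O)C(=O)C=C(OC)C3=O)[C@@H]2C1 | intermediate
28 | methyl 2,4-dihydroxybenzoate | COC(=O)c1ccc(O)cc1O | starting material
29 | methyl 2,4-dihydroxy-5-iodobenzoate | COC(=O)c1cc(I)c(O)cc1O | intermediate
30 | methyl 5-iodo-2,4-bis(methoxymethoxy)benzoate | COC(=O)c1cc(I)c(OCOC)cc1OCOC | intermediate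
31 | [5-(methoxycarbonyl)-2,4-bis(methoxymethoxy)phenyl]magnesium chloride | COC(=O)c1cc([Mg]Cl)c(OCOC)cc1OCOC | intermediate
32 | C11 carbinol on C5 of methyl 2,4-bis(methoxymethoxy)benzoate (C11 epimers; exocyclic alkene) | C1CC(=C)[C@@]2(C)CC[C@H](C)[C@@](C)(C(O)c3cc(C(=O)OC)c(OCOC)cc3OCOC)[C@@H]2C1 | intermediate
33 | O-alkyl S-methyl xanthate of 32 | C1CC(=C)[C@@]2(C)CC[C@H](C)[C@@](C)(C(OC(=S)SC)c3cc(C(=O)OC)c(OCOC)cc3OCOC)[C@@H]2C1 | intermediate
34 | methyl 5-(decalinylmethyl)-2,4-bis(methoxymethoxy)benzoate (exocyclic alkene) | C1CC(=C)[C@@]2(C)CC[C@H](C)[C@@](C)(Cc3cc(C(=O)OC)c(OCOC)cc3OCOC)[C@@H]2C1 | intermediate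
35 | methyl 5-(decalinylmethyl)-2,4-dihydroxybenzoate (exocyclic alkene) | C1CC(=C)[C@@]2(C)CC[C@H](C)[C@@](C)(Cc3cc(C(=O)OC)c(O)cc3O)[C@@H]2C1 | intermediate
36 | methyl 5-(decalinylmethyl)-2,4-dihydroxy-3-[(E)-(4-nitrophenyl)diazenyl]benzoate | C1CC(=C)[C@@]2(C)CC[C@H](C)[C@@](C)(Cc3cc(C(=O)OC)c(O)c(/N=N/c4ccc(cc4)[N+](=O)[O-])c3O)[C@@H]2C1 | intermediate
37 | methyl 3-amino-5-(decalinylmethyl)-2,4-dihydroxybenzoate (exocyclic alkene) | C1CC(=C)[C@@]2(C)CC[C@H](C)[C@@](C)(Cc3cc(C(=O)OC)c(O)c(N)c3O)[C@@H]2C1 | intermediate
38 | nakijiquinone E (both decalins 5S,8S,9R,10S) | C=C1CCC[C@H]2[C@](C)(Cc3cc(C(=O)OC)c(O)c(NC4=CC(=O)C(O)=C(C[C@]5(C)[C@@H](C)CC[C@]6(C)C(C)=CCC[C@@H]56)C4=O)c3O)[C@@H](C)CC[C@]12C | target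

## Step count and least certain steps

Total: 29 steps. Longest linear sequence: 20 steps (3 through steps 2–14 to 19, then steps 23–28 to 37, then step 29).

Step 6 (key step). The cycloaddition may be slow, because the reactive s-cis conformer of 7 has a methyl group inside. The strong Lewis acid could then ionise or oligomerise the allylic silyl ether, and enantiofacial control would erode if an uncatalysed pathway or a pathway bound at the C4 carbonyl competed. Fallback, from 2 and 7: run the cycloaddition with SnCl4 in CH2Cl2 at −78 °C. Chelation between the C1 carbonyl and the methoxy oxygen enforces the same regiochemistry and endo approach, and should give 8 together with the mirror-image adduct F1. The two are separated by preparative chromatography on a chiral stationary phase, and the route is rejoined at 8.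

Step 9. Protonation of the C10 carbanion could occur partly from the β face, giving the cis fusion, and over-reduction could set in if the dienolate were protonated before the metal is consumed. Fallback, from 8: form the enolate with KN(SiMe3)2 and protonate it at −78 °C with 2,6-di-tert-butylphenol from the face anti to the two β methyls, which should give the trans-fused dione F2. A Luche reduction (NaBH4, CeCl3) then reduces only the C1 ketone, since C4 is a vinylogous ester, to the C1 alcohol F3. This is converted to the S-methyl xanthate F4 and deoxygenated with Bu3SnH and AIBN; the route is rejoined at 13.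

Step 10. Facial selectivity at C8 could be poor because the α face carries the CH2OSi group, and reduction of the hindered trisubstituted alkene could be incomplete. Fallback, from 13: Bu4NF gives the homoallylic alcohol F5. Hydroxyl-directed hydrogenation with [Ir(cod)(PCy3)(py)]PF6 in CH2Cl2 delivers hydrogen to the α face from the C11 hydroxyl and gives the 8β-methyl alcohol F6. Re-silylation gives the silyl ether F7, and hydrogenation of its vinylogous ester alkene over Pd/C rejoins the route at 14.

Step 27. Coupling at a position flanked by two oxygens on an ester-deactivated ring may be slow, so that diazonium decomposition competes. Fallback, from 35: nitration with one equivalent of HNO3 in AcOH/CH2Cl2 at 0 °C, where C3 is the only activated open position, gives the nitro compound F8. Reduction with Zn and NH4Cl rejoins the route at 37.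

Step 29. Addition of the hindered aniline to the electron-rich hydroxyquinone may be slow, and prolonged warming invites oxidation of the aminoresorcinol by the quinone or ring closure of an ortho hydroxyl onto the quinone. Fallback, from 27: complete hydrolysis with aqueous NaOH followed by acid gives the dihydroxyquinone F9. Acid-catalysed condensation of F9 with 37 in AcOH/EtOH at 23 °C exchanges the hydroxyl remote from the alkyl group, the known behaviour of 2,5-dihydroxy-3-alkylquinones with anilines, and arrives at 38.

## Further compounds

F1 | step 6 | mirror image of 8 (ent-8) | COC1=CC(=O)[C@]2(C)CC=C(C)[C@](C)(CO[Si](C)(C)C(C)(C)C)[C@@H]2C1=O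
F2 | step 9 | trans-fused dione, C10 epimer of 8 (H-10 α) | COC1=CC(=O)[C@@]2(C)CC=C(C)[C@@](C)(CO[Si](C)(C)C(C)(C)C)[C@@H]2C1=O
F3 | step 9 | C1 alcohol of F2 (C1 epimers; C4 vinylogous ester intact) | COC1=CC(=O)[C@@]2(C)CC=C(C)[C@@](C)(CO[Si](C)(C)C(C)(C)C)[C@@H]2C1O
F4 | step 9 | O-alkyl S-methyl xanthate of F3 | COC1=CC(=O)[C@@]2(C)CC=C(C)[C@@](C)(CO[Si](C)(C)C(C)(C)C)[C@@H]2C1OC(=S)SC
F5 | step 10 | C11 alcohol of 13 | COC1=CC(=O)[C@@]2(C)CC=C(C)[C@@](C)(CO)[C@@H]2C1
F6 | step 10 | 8β-methyl C11 alcohol (C7–C8 saturated vinylogous ester) | COC1=CC(=O)[C@@]2(C)CC[C@H](C)[C@@](C)(CO)[C@@H]2C1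
F7 | step 10 | tert-butyldimethylsilyl ether of F6 | COC1=CC(=O)[C@@]2(C)CC[C@H](C)[C@@](C)(CO[Si](C)(C)C(C)(C)C)[C@@H]2C1
F8 | step 27 | methyl 5-(decalinylmethyl)-2,4-dihydroxy-3-nitrobenzoate | C1CC(=C)[C@@]2(C)CC[C@H](C)[C@@](C)(Cc3cc(C(=O)OC)c(O)c([N+](=O)[O-])c3O)[C@@H]2C1
F9 | step 29 | 2,5-dihydroxy-3-(decalinylmethyl)-1,4-benzoquinone (endocyclic alkene) | C1C=C(C)[C@@]2(C)CC[C@H](C)[C@@](C)(CC3=C(O)C(=O)C=C(O)C3=O)[C@@H]2C1
A1 | alternative 1 | acyclic vinylallene (E)-2-methyl-enal with C4 ketal | O=C/C(C)=C/CCCC1(OCCO1)/C(C)=C/C=C=C
A2 | alternative 1 | trans-decalin dienyl aldehyde, C4 ketal | O1CCOC12CCC[C@H]3[C@](C)(C=O)C(=C)C=C[C@]23C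
A3 | alternative 2 | 4-alkenyl-4-hydroxy-3-(arylamino)cyclobutenone (carbinol centre and enol ether geometry not defined) | CCOC=C(C[C@]5(C)[C@@H](C)CC[C@]6(C)C(C)=CCC[C@@H]56)C1(O)C(Nc2c(OCOC)c(C(=O)OC)cc(C[C@]3(C)[C@@H](C)CC[C@]4(C)C(=C)CCC[C@@H]34)c2OCOC)=CC1=O
A4 | alternative 2 | arylamino ethoxy hydroquinone | CCOc1c(O)cc(Nc2c(OCOC)c(C(=O)OC)cc(C[C@]3(C)[C@@H](C)CC[C@]4(C)C(=C)CCC[C@@H]34)c2OCOC)c(O)c1C[C@]5(C)[C@@H](C)CC[C@]6(C)C(C)=CCC[C@@H]56
A5 | alternative 3 | geranylgeranyl diphosphate | CC(C)=CCC/C(C)=C/CC/C(C)=C/CC/C(C)=C/COP(=O)(O)OP(=O)(O)O
A6 | alternative 3 | kolavenyl diphosphate, enantiomer matching the target | OP(=O)(O)OP(=O)(O)OC/C=C(\C)CC[C@]1(C)[C@@H](C)CC[C@]2(C)C(C)=CCC[C@@H]12
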